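## Structural features

The target is a diaryl ether of two benzene rings with no other ring and no stereocentre, so no stereocentres stand next to each other and every problem is one of regiochemistry. Ring A carries the bridging oxygen on C1, methoxyls on C2 and C6 and a propyl chain on C4. Ring B carries the bridging oxygen on C1, a free hydroxyl on C2, a methoxyl on C3 and a 3-hydroxypropyl chain on C5. The fragile parts are the electron-rich ring B with its free phenol (open to oxidation and to electrophilic attack at C4 and C6) and the primary alcohol; the aryl methyl ethers also rule out strong Lewis acids. The real difficulty is the bridging oxygen: it has three ortho oxygen substituents and joins two electron-rich rings, the worst case for metal-mediated aryl–oxygen coupling and for nucleophilic aromatic substitution. A second difficulty is that the neighbouring oxygens on C1 and C2 of ring B must end differently (ether and free hydroxyl). The key step uses the fact that ring A, with oxygen on C1, C2 and C6 and carbon on C4, is the aromatized form of a 2-aryloxy-5-propylcyclohexane-1,3-dione. In that form C1 is an sp3 carbon next to a ketone and bearing the aryloxy group, so the C1–C2 bond can be made by acylating its enolate while the hindered oxygen is still part of a plain aryloxymethyl ketone. Because ring A is symmetric about the C1–C4 axis, aromatization and methylation of the dione cannot give regioisomers.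

## Logic of the disconnections

**17 to 16.** The O–H bonds on C2 of ring B and at the end of the side chain are traced back to two O–CH2Ph bonds. Both hydroxyls would consume base or be alkylated in the ring-forming and methylation steps. The gain is that 16 has no acidic hydrogen, and both masks fall in one operation. The forward step must cleave two benzylic C–O bonds without touching the diaryl ether or the methyl ethers.

**16 to 15.** The O–CH3 bond on C2 of ring A is cut. The oxidation that creates ring A cannot be relied on to deliver both methyl ethers, so one is added afterwards. The gain is that a mixture of mono- and dimethyl ethers converges on 16. The forward step must methylate a phenol oxygen that lies next to the aryloxy group.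

**15 to 14.** Ring A is taken down one oxidation level and its remaining O–CH3 bond is cut. This turns C1 of ring A into an sp3 carbon between two carbonyls, the functionality that a Claisen condensation produces. The gain is that an aromatic ring is replaced by a ring that can be closed with carbonyl chemistry. The forward oxidation must spare ring B and both benzyl ethers.

**14 to 13.** The C1–C2 bond of ring A is cut, opening the ring to an acyclic keto ester. The bridging oxygen then sits on a CH2 group next to a ketone, so it can be introduced by simple alkylation. The forward step needs the enolate at the aryloxy-bearing carbon to be the one that attacks the ester.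

**13 to 7 and 12.** The O–CH2 bond between the ring B oxygen and C6 of the chain is cut. This divides the molecule into two pieces of similar size and makes the route convergent. The forward step is O-alkylation of an ortho-substituted phenol at a primary, carbonyl-activated carbon. It requires that 7 has only one free hydroxyl.

**12 to 9.** The C5–C6 bond and the C–Br bond of 12 are cut, removing one carbon and returning to a carboxylic acid. The forward step is a one-carbon homologation of the acid to a bromomethyl ketone that leaves the methyl ester alone.

**9 to 8.** The ester C–O bond is cut to give a cyclic anhydride. The two carbonyls of 8 are equivalent, so their differentiation needs no protecting group and raises no regiochemical question.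

**7 to 5.** The C1–O bond of ring B is exchanged for a C1–CHO bond. The formyl carbon marks which of the two neighbouring oxygens will be the free phenol, so the C1/C2 differentiation is settled by constitution. The forward step needs aryl migration in a peracid oxidation.

**5 to 2 and 3.** The bond between C5 of ring B and the first chain carbon is cut. The three-carbon chain then arrives complete and already benzyl-protected from 3, through 4. The forward step needs regioselective hydroboration and an sp3–sp2 coupling that tolerates the aldehyde.

**2 to 1.** The O–benzyl bond on C2 of ring B is cut. 1 is a purchasable arene that already holds the bromine, the formyl group, the hydroxyl and the methoxyl in the required positions.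

## Other disconnections considered

**Alternative 1:** The cut runs through ring B at C1–C6 and C2–C3. C1 and C2 would come from the bis(trimethylsilyl) ketene acetal of (2,6-dimethoxy-4-propylphenoxy)acetic acid A2, made from 2,6-dimethoxy-4-propylphenol A1 by O-alkylation with a haloacetate, hydrolysis and silylation. C3 to C6 would come from methyl 3-bromocoumalate A3.

- Forward key step: the electron-rich A2 would bond through its aryloxy-bearing carbon to C6 of A3 and through its acetal carbon to C3. Decarboxylative cycloreversion and loss of silanol would then aromatize the adduct to methyl 3-bromo-5-(2,6-dimethoxy-4-propylphenoxy)-4-hydroxybenzoate A4.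
- In its favour: ring A is bought complete as A1, so it needs neither oxidation nor methylation; on this point the alternative is the better plan. The hindered oxygen is again installed as an alkyl aryl ether before the second ring exists, which makes it the equal of the chosen plan in avoiding aryl–oxygen coupling. The polarities of A2 and A3 match.
- Against it here: A4 has bromine where the C3 methoxyl must stand and an ester where a three-carbon alcohol chain is needed. The key step would be followed by a copper-mediated methoxylation beside a free phenol and a two-carbon homologation with reductions, roughly five more operations. A3 must also be prepared first.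
- Comparison: on structure, the chosen plan delivers ring B with every substituent in its final form, while the alternative delivers ring A in final form. On mechanism, the alternative relies on an electronically controlled cycloaddition followed by two eliminations in one flask, whereas ring size enforces the selectivity of the chosen closure. On step economy, the steps saved on ring A would probably be spent again on ring B, so the alternative is expected to be no shorter and probably somewhat longer.

**Alternative 2:** The cut is made on the ring B side of the bridging oxygen (C1–O), together with the C2–O bond, which is taken back to C2–I. Ring B becomes an aryne generated from 5-[3-(benzyloxy)propyl]-3-methoxy-2-(trimethylsilyl)phenyl trifluoromethanesulfonate A5.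

- Forward key step: a fluoride source would trigger 1,2-elimination from A5. The potassium phenoxide of A1 would add at C1, the aryne carbon remote from the methoxyl. The aryl anion formed at C2 would take iodine from a perfluoroalkyl iodide, giving 5-[3-(benzyloxy)propyl]-1-(2,6-dimethoxy-4-propylphenoxy)-2-iodo-3-methoxybenzene A6. No ring is formed.
- In its favour: both rings enter intact and the hindered bond and a C2 handle are made in one operation; in convergence, and probably in total step count, this alternative is the better one. An aryne is reactive enough to accept a phenoxide with two ortho substituents. The regiochemistry of addition to 3-alkoxyarynes follows from aryne distortion and from inductive stabilisation of the anion beside the methoxyl.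
- Against it here: A5 requires ortho-silylation between two oxygen functions of a phenol that already carries the side chain, several steps in itself. The short-lived aryl anion may be protonated instead of iodinated, which would give an ether that cannot be advanced. The iodide of A6, wedged between the aryloxy and methoxy groups, must still be converted into a hydroxyl before deprotection.
- Comparison: on structure, both plans reach the right substitution, but the chosen plan fixes the C1/C2 oxygen pattern through the constitution of 1, while here it depends on two selectivities of a three-component event. On mechanism, the chosen closure is under thermodynamic control and the aryne trapping is under kinetic control. On step economy, the alternative is ahead if A5 can be reached in four or five steps.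

**Alternative 3:** The cut goes through ring A at C4–C5 and C2–C3. The fragments are 2-{2-(benzyloxy)-5-[3-(benzyloxy)propyl]-3-methoxyphenoxy}-4-chloro-3-methoxycyclobut-2-en-1-one A7, a squarate-derived cyclobutenone that would be made from 7, and tributyl(pent-1-en-2-yl)stannane A8.

- Forward key step: Stille coupling under zerovalent palladium catalysis would join C4 of A7 to the stannylated carbon of A8. The 4-alkenylcyclobutenone would open in a four-electron electrocyclic reaction to a dienylketene, which would close in a six-electron electrocyclization and tautomerise to 2-{2-(benzyloxy)-5-[3-(benzyloxy)propyl]-3-methoxyphenoxy}-3-methoxy-5-propylphenol A9. A9 has the same constitution as 15.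
- In its favour: ring A is formed directly at the aromatic oxidation level, so no separate oxidation is needed; on this point the alternative is the better plan. The bridging oxygen is introduced by addition–elimination of 7 to a squarate ester, again not by aryl–oxygen coupling, and the endgame from A9 is the same as from 15; on both points the plans are equal.
- Against it here: A7 requires a mixed aryl methyl squarate, reduction of only the carbonyl next to the methoxy-bearing carbon, and replacement of hydroxyl by chloride without allylic transposition. Each of these three operations carries a selectivity question. A8 is a toxic organotin reagent whose branched regiochemistry must be secured, and the cyclobutenones are sensitive to heat and water.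
- Comparison: on structure, the outcome is the same compound. On mechanism, the pericyclic cascade fixes the hydroxyl next to C1 once the alkenylcyclobutenone exists, but the regiochemical burden is moved to the preparation of A7, whereas 13 is assembled from the symmetric 8 without any such question. On step economy, the two are about equal (six steps from 7 to the target here against five plus two for 12), with costlier and less benign reagents in the alternative.

Key step: step 7

Remark on the chemistry: 1, 3 and 8 are taken to be purchasable. The propyl-bearing carbon is a stereocentre in 9–13 (and in the enol form of 14); these are carried as racemates because that carbon becomes the planar C4 of ring A.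

Remark on the chemistry: 14 is written as the diketone but is expected to exist largely as its enol.

## Route

Step 1
Reactants: 1 5-bromo-2-hydroxy-3-methoxybenzaldehyde
Product: 2 2-(benzyloxy)-5-bromo-3-methoxybenzaldehyde
Conditions: BnBr, K2CO3, DMF, rt
Reagents that add atoms: benzyl bromide, BrCc1ccccc1
Why: Williamson O-benzylation of the only acidic hydroxyl through its potassium phenoxide in a polar aprotic solvent. Benzyl is chosen because it survives every later step and leaves together with the side-chain benzyl ether in step 10.

Step 2
Reactants: 2 2-(benzyloxy)-5-bromo-3-methoxybenzaldehyde; 3 allyl benzyl ether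
Product: 5 2-(benzyloxy)-5-[3-(benzyloxy)propyl]-3-methoxybenzaldehyde, via alkylborane 4 (not isolated)
Conditions: 3, 9-BBN, THF, 0 °C → rt; then 2, PdCl2(dppf) (3 mol %), K3PO4 (aq), THF–DMF, 60 °C
Reagents that add atoms: none
Why: Anti-Markovnikov hydroboration of the terminal alkene of 3 gives the primary alkylborane 4, which enters a B-alkyl Suzuki–Miyaura coupling (oxidative addition of zerovalent palladium into the C–Br bond, base-assisted transmetallation, reductive elimination) and joins C5 of ring B to the chain. A slight excess of 3 over 9-BBN should leave no B–H to reduce the aldehyde, and phosphate in place of hydroxide avoids Cannizzaro chemistry.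

Step 3
Reactants: 5 2-(benzyloxy)-5-[3-(benzyloxy)propyl]-3-methoxybenzaldehyde
Product: 7 2-(benzyloxy)-5-[3-(benzyloxy)propyl]-3-methoxyphenol, via aryl formate 6 (not isolated)
Conditions: mCPBA, CH2Cl2, 0 °C → rt; aq NaHCO3 wash; then K2CO3 (cat.), MeOH, rt
Reagents that add atoms: 3-chloroperoxybenzoic acid (mCPBA), O=C(OO)c1cccc(Cl)c1
Why: Baeyer–Villiger oxidation of an ortho-alkoxybenzaldehyde (Dakin-type outcome): in the Criegee adduct the electron-rich aryl group migrates in preference to hydride, and the formate 6 is methanolysed to the phenol. The new oxygen stands on the carbon that carried the formyl group, so C1–OH is free while C2–O stays benzylated.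

Step 4
Reactants: 8 3-propylglutaric anhydride (4-propyloxane-2,6-dione)
Product: 9 3-(2-methoxy-2-oxoethyl)hexanoic acid (racemic)
Conditions: MeOH, reflux
Reagents that add atoms: methanol, CO
Why: Alcoholysis of a cyclic anhydride. The two carbonyls of 8 are equivalent by symmetry, so a single racemic half-ester should form and the two carboxyl carbons are told apart without a protecting group.

Step 5
Reactants: 9 3-(2-methoxy-2-oxoethyl)hexanoic acid
Product: 12 methyl 6-bromo-5-oxo-3-propylhexanoate (racemic), via acid chloride 10 (not isolated), via diazoketone 11 (not isolated)
Conditions: (COCl)2, DMF (cat.), CH2Cl2, rt; then TMSCHN2 (2 equiv), THF–MeCN, 0 °C; then 48% aq HBr, 0 °C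
Reagents that add atoms: (trimethylsilyl)diazomethane, C[Si](C)(C)C=[N+]=[N-]; hydrogen bromide, Br
Why: Acid chloride formation is followed by C-acylation of the silyl diazomethane to the diazoketone (first stage of an Arndt–Eistert sequence, the silyl group leaving as Me3SiCl), then protonation and displacement of N2 by bromide. The methyl ester is inert to all three reagents at 0 °C, and the silylated reagent serves as the non-explosive substitute for diazomethane.

Step 6
Reactants: 7 2-(benzyloxy)-5-[3-(benzyloxy)propyl]-3-methoxyphenol; 12 methyl 6-bromo-5-oxo-3-propylhexanoate
Product: 13 methyl 6-{2-(benzyloxy)-5-[3-(benzyloxy)propyl]-3-methoxyphenoxy}-5-oxo-3-propylhexanoate (racemic)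
Conditions: K2CO3, acetone, 50 °C
Reagents that add atoms: none
Why: Williamson ether synthesis: the potassium phenoxide of 7, its only acidic site, displaces bromide from the strongly SN2-activated alpha-bromo ketone. The hindered ring B oxygen is thus alkylated at a primary carbon and never has to be arylated.

Step 7
Reactants: 13 methyl 6-{2-(benzyloxy)-5-[3-(benzyloxy)propyl]-3-methoxyphenoxy}-5-oxo-3-propylhexanoate
Product: 14 2-{2-(benzyloxy)-5-[3-(benzyloxy)propyl]-3-methoxyphenoxy}-5-propylcyclohexane-1,3-dione
Conditions: KOtBu (2.2 equiv), THF, 0 °C → rt; then 1 M HCl
Reagents that add atoms: none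
Why: tert-Butoxide deprotonates 13 reversibly at C6, the carbon between the ketone and the aryloxy oxygen and the most acidic C–H of the chain; this enolate carbon adds to the ester carbonyl C1, and collapse of the tetrahedral intermediate expels methoxide and forms the bond that is C1–C2 of ring A. The closest known reaction type is the Claisen (Dieckmann-type) cyclization of 5-oxo esters to cyclohexane-1,3-diones, including closures through a substituted alpha carbon that give 2-substituted diones. The one ring is closed in the 6-(enolendo)-exo-trig mode, with the enolate double bond inside the new ring and the ester carbonyl outside it. No stereocentre of consequence is created: C2 of 14 is an enolised, doubly activated carbon, and the centre at C5 inherited from 13 later becomes an sp2 carbon of ring A. The step needs site selectivity among three possible enolates, and ring size secures it, because the C4 enolate and the ester enolate could only close four-membered rings and form reversibly. Any enol lactone from O-acylation should be reopened by alkoxide and funnelled to the C-acylated product. The equilibrium is drawn forward by deprotonation of 14, a vinylogous acid, to its delocalised potassium enolate, which is why more than two equivalents of base and an acidic quench are used. Benzyl ethers, methyl ethers and the alkyl aryl ether are inert to tert-butoxide, and with no free hydroxyl present no base is wasted and no transesterification can occur.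

Step 8
Reactants: 14 2-{2-(benzyloxy)-5-[3-(benzyloxy)propyl]-3-methoxyphenoxy}-5-propylcyclohexane-1,3-dione
Product: 15 2-{2-(benzyloxy)-5-[3-(benzyloxy)propyl]-3-methoxyphenoxy}-3-methoxy-5-propylphenol
Conditions: I2 (2.2 equiv), MeOH, reflux
Reagents that add atoms: methanol, CO
Why: Iodine–methanol aromatization of a cyclohexane-1,3-dione: the HI formed catalyses conversion of the enolised dione into its methyl enol ether, and alpha'-iodination through the dienol followed by loss of HI gives a cyclohexadienone that tautomerises to the resorcinol monomethyl ether. Since 14 is symmetric about its C2–C5 axis only one monoether can form. Any 16 formed by ketalisation before oxidation is carried into step 9.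

Step 9
Reactants: 15 2-{2-(benzyloxy)-5-[3-(benzyloxy)propyl]-3-methoxyphenoxy}-3-methoxy-5-propylphenol
Product: 16 2-(benzyloxy)-5-[3-(benzyloxy)propyl]-1-(2,6-dimethoxy-4-propylphenoxy)-3-methoxybenzene
Conditions: MeI, K2CO3, DMF, rt
Reagents that add atoms: iodomethane, CI
Why: Williamson O-methylation of the remaining ring A phenol. The phenoxide beside the aryloxy group is still open to the small electrophile, and the step converges whatever mixture step 8 delivers on the single dimethyl ether.

Step 10
Reactants: 16 2-(benzyloxy)-5-[3-(benzyloxy)propyl]-1-(2,6-dimethoxy-4-propylphenoxy)-3-methoxybenzene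
Product: 17 2-(2,6-dimethoxy-4-propylphenoxy)-4-(3-hydroxypropyl)-6-methoxyphenol
Conditions: H2 (1 atm), Pd/C, EtOAc–MeOH, rt
Reagents that add atoms: none
Why: Catalytic hydrogenolysis of the aryl benzyl and the alkyl benzyl ether over palladium releases the phenol and the primary alcohol, with toluene as the only by-product. The diaryl ether, the aryl methyl ethers and the saturated chains are inert to H2 at 1 atm and rt.

## Compound list

1 | 5-bromo-2-hydroxy-3-methoxybenzaldehyde | COc1cc(Br)cc(C=O)c1O | starting material
2 | 2-(benzyloxy)-5-bromo-3-methoxybenzaldehyde | COc1cc(Br)cc(C=O)c1OCc1ccccc1 | intermediate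
3 | allyl benzyl ether, [(prop-2-en-1-yloxy)methyl]benzene | C=CCOCc1ccccc1 | starting material
4 | 9-[3-(benzyloxy)propyl]-9-borabicyclo[3.3.1]nonane | C(CCB1C2CCCC1CCC2)OCc1ccccc1 | intermediate
5 | 2-(benzyloxy)-5-[3-(benzyloxy)propyl]-3-methoxybenzaldehyde | COc1cc(CCCOCc2ccccc2)cc(C=O)c1OCc1ccccc1 | intermediate
6 | 2-(benzyloxy)-5-[3-(benzyloxy)propyl]-3-methoxyphenyl formate | COc1cc(CCCOCc2ccccc2)cc(OC=O)c1OCc1ccccc1 | intermediate
7 | 2-(benzyloxy)-5-[3-(benzyloxy)propyl]-3-methoxyphenol | COc1cc(CCCOCc2ccccc2)cc(O)c1OCc1ccccc1 | intermediate
8 | 3-propylglutaric anhydride, 4-propyloxane-2,6-dione | CCCC1CC(=O)OC(=O)C1 | starting material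
9 | 3-(2-methoxy-2-oxoethyl)hexanoic acid, racemic | CCCC(CC(=O)O)CC(=O)OC | intermediate
10 | methyl 5-chloro-5-oxo-3-propylpentanoate, racemic | CCCC(CC(=O)Cl)CC(=O)OC | intermediate
11 | methyl 6-diazo-5-oxo-3-propylhexanoate, racemic | CCCC(CC(=O)OC)CC(=O)C=[N+]=[N-] | intermediate
12 | methyl 6-bromo-5-oxo-3-propylhexanoate, racemic | CCCC(CC(=O)OC)CC(=O)CBr | intermediate
13 | methyl 6-{2-(benzyloxy)-5-[3-(benzyloxy)propyl]-3-methoxyphenoxy}-5-oxo-3-propylhexanoate, racemic | COC(=O)CC(CCC)CC(=O)COc1cc(CCCOCc2ccccc2)cc(OC)c1OCc1ccccc1 | intermediate
14 | 2-{2-(benzyloxy)-5-[3-(benzyloxy)propyl]-3-methoxyphenoxy}-5-propylcyclohexane-1,3-dione, configuration immaterial | CCCC1CC(=O)C(Oc2cc(CCCOCc3ccccc3)cc(OC)c2OCc2ccccc2)C(=O)C1 | intermediate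
15 | 2-{2-(benzyloxy)-5-[3-(benzyloxy)propyl]-3-methoxyphenoxy}-3-methoxy-5-propylphenol | CCCc1cc(O)c(Oc2cc(CCCOCc3ccccc3)cc(OC)c2OCc2ccccc2)c(OC)c1 | intermediate
16 | 2-(benzyloxy)-5-[3-(benzyloxy)propyl]-1-(2,6-dimethoxy-4-propylphenoxy)-3-methoxybenzene | CCCc1cc(OC)c(Oc2cc(CCCOCc3ccccc3)cc(OC)c2OCc2ccccc2)c(OC)c1 | intermediate
17 | 2-(2,6-dimethoxy-4-propylphenoxy)-4-(3-hydroxypropyl)-6-methoxyphenol, no stereocentre | CCCc1cc(OC)c(Oc2cc(CCCO)cc(OC)c2O)c(OC)c1 | target

## Step count and least certain steps

Total step count: 10. Longest linear sequence: 8 steps (1 → 2 → 5 → 7 → 13 → 14 → 15 → 16 → 17, steps 1–3 and 6–10). Steps 4 and 5 form the second branch, which joins at step 6.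

**Step 7 (key step).** The most likely failure is intermolecular Claisen or aldol condensation outrunning ring closure, or base-induced retro-Michael fragmentation of the 1,5-dicarbonyl chain. Both are possible because every enolate of 13 forms reversibly, and the bulky aryloxy group on the nucleophilic carbon may slow the closure. The fallback attaches the oxygen to a preformed dione ring. Setting out from 7, purchasable 5-propylcyclohexane-1,3-dione F1 is converted by diazo transfer (4-acetamidobenzenesulfonyl azide, Et3N, MeCN) into 2-diazo-5-propylcyclohexane-1,3-dione F2. Insertion of the rhodium carbenoid from F2 into the O–H bond of 7 (Rh2(OAc)4 cat., benzene, 60 °C) should give 14, where the route is rejoined.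

**Step 8.** The most likely failure is acid cleavage of the aryl benzyl ether by the HI formed in hot methanol, electrophilic iodination of ring B at C4 or C6, or arrest at the enol ether stage. The fallback dehydrogenates stepwise without halogen or strong acid, setting out from 14. Trimethyl orthoformate in MeOH with catalytic TsOH gives the vinylogous ester 2-{2-(benzyloxy)-5-[3-(benzyloxy)propyl]-3-methoxyphenoxy}-3-methoxy-5-propylcyclohex-2-en-1-one F3. Kinetic deprotonation at C6 with LiN(iPr)2 and trapping with Me3SiCl (THF, −78 °C) gives the cross-conjugated silyl dienol ether [(6-{2-(benzyloxy)-5-[3-(benzyloxy)propyl]-3-methoxyphenoxy}-5-methoxy-3-propylcyclohexa-1,5-dien-1-yl)oxy]trimethylsilane F4. Saegusa–Ito oxidation with Pd(OAc)2 in MeCN then forms the dienone, which should tautomerise to 15, where the route is rejoined.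

**Step 2.** The most likely failure is reduction of the formyl group by boron hydride species, or slow transmetallation that leaves room for protodehalogenation and beta-hydride elimination. The fallback removes the carbonyl group before any organoboron reagent is present, setting out from 2. Baeyer–Villiger oxidation (mCPBA, CH2Cl2) gives 2-(benzyloxy)-5-bromo-3-methoxyphenyl formate F5, and methanolysis (K2CO3 cat., MeOH) gives 2-(benzyloxy)-5-bromo-3-methoxyphenol F6. B-alkyl Suzuki–Miyaura coupling of F6 with 4 (Pd(OAc)2, 2-dicyclohexylphosphino-2',6'-dimethoxybiphenyl, K3PO4 in excess, THF–H2O, 60 °C) should give 7 directly, where the route is rejoined.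

**Step 5.** The most likely failure is sluggish acylation of the weakly nucleophilic silyl diazomethane, halide scrambling between chloride and bromide in the acid quench, or reclosure of the half-ester chloride to the anhydride. The fallback avoids diazo compounds and forms the ether at a doubly activated carbon, setting out from 9 through its chloride 10.
- Acylation of the magnesium enolate of potassium methyl malonate (MgCl2, Et3N, MeCN), with decarboxylation on acidic work-up, gives dimethyl 3-oxo-5-propylheptanedioate F7.
- SO2Cl2 (CH2Cl2, 0 °C) chlorinates the active methylene and gives dimethyl 2-chloro-3-oxo-5-propylheptanedioate F8.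
- The potassium phenoxide of 7 (K2CO3, acetone) displaces chloride and gives dimethyl 2-{2-(benzyloxy)-5-[3-(benzyloxy)propyl]-3-methoxyphenoxy}-3-oxo-5-propylheptanedioate F9.
- Krapcho demethoxycarbonylation (LiCl, wet DMSO, 130 °C) removes only the beta-keto ester carboxyl and should give 13, where the route is rejoined.

## Further compounds

F1 | step 7 | 5-propylcyclohexane-1,3-dione | CCCC1CC(=O)CC(=O)C1
F2 | step 7 | 2-diazo-5-propylcyclohexane-1,3-dione | CCCC1CC(=O)C(=[N+]=[N-])C(=O)C1
F3 | step 8 | 2-{2-(benzyloxy)-5-[3-(benzyloxy)propyl]-3-methoxyphenoxy}-3-methoxy-5-propylcyclohex-2-en-1-one, racemic | CCCC1CC(=O)C(Oc2cc(CCCOCc3ccccc3)cc(OC)c2OCc2ccccc2)=C(OC)C1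
F4 | step 8 | [(6-{2-(benzyloxy)-5-[3-(benzyloxy)propyl]-3-methoxyphenoxy}-5-methoxy-3-propylcyclohexa-1,5-dien-1-yl)oxy]trimethylsilane, racemic | CCCC1CC(OC)=C(Oc2cc(CCCOCc3ccccc3)cc(OC)c2OCc2ccccc2)C(O[Si](C)(C)C)=C1
F5 | step 2 | 2-(benzyloxy)-5-bromo-3-methoxyphenyl formate | O=COc1cc(Br)cc(OC)c1OCc1ccccc1
F6 | step 2 | 2-(benzyloxy)-5-bromo-3-methoxyphenol | Oc1cc(Br)cc(OC)c1OCc1ccccc1
F7 | step 5 | dimethyl 3-oxo-5-propylheptanedioate, racemic | CCCC(CC(=O)OC)CC(=O)CC(=O)OC
F8 | step 5 | dimethyl 2-chloro-3-oxo-5-propylheptanedioate, mixture of diastereomers | CCCC(CC(=O)OC)CC(=O)C(Cl)C(=O)OC
F9 | step 5 | dimethyl 2-{2-(benzyloxy)-5-[3-(benzyloxy)propyl]-3-methoxyphenoxy}-3-oxo-5-propylheptanedioate, mixture of diastereomers | CCCC(CC(=O)OC)CC(=O)C(Oc1cc(CCCOCc2ccccc2)cc(OC)c1OCc1ccccc1)C(=O)OC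
A1 | alternative 1 | 2,6-dimethoxy-4-propylphenol | CCCc1cc(OC)c(O)c(OC)c1
A2 | alternative 1 | bis(trimethylsilyl) ketene acetal of (2,6-dimethoxy-4-propylphenoxy)acetic acid | CCCc1cc(OC)c(OC=C(O[Si](C)(C)C)O[Si](C)(C)C)c(OC)c1
A3 | alternative 1 | methyl 3-bromocoumalate, methyl 3-bromo-2-oxo-2H-pyran-5-carboxylate | COC(=O)C1=COC(=O)C(Br)=C1
A4 | alternative 1 | methyl 3-bromo-5-(2,6-dimethoxy-4-propylphenoxy)-4-hydroxybenzoate | CCCc1cc(OC)c(Oc2cc(C(=O)OC)cc(Br)c2O)c(OC)c1
A5 | alternative 2 | 5-[3-(benzyloxy)propyl]-3-methoxy-2-(trimethylsilyl)phenyl trifluoromethanesulfonate | COc1cc(CCCOCc2ccccc2)cc(OS(=O)(=O)C(F)(F)F)c1[Si](C)(C)C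
A6 | alternative 2 | 5-[3-(benzyloxy)propyl]-1-(2,6-dimethoxy-4-propylphenoxy)-2-iodo-3-methoxybenzene | CCCc1cc(OC)c(Oc2cc(CCCOCc3ccccc3)cc(OC)c2I)c(OC)c1
A7 | alternative 3 | 2-{2-(benzyloxy)-5-[3-(benzyloxy)propyl]-3-methoxyphenoxy}-4-chloro-3-methoxycyclobut-2-en-1-one, racemic | COC1=C(Oc2cc(CCCOCc3ccccc3)cc(OC)c2OCc2ccccc2)C(=O)C1Cl
A8 | alternative 3 | tributyl(pent-1-en-2-yl)stannane | CCCC(=C)[Sn](CCCC)(CCCC)CCCC
A9 | alternative 3 | 2-{2-(benzyloxy)-5-[3-(benzyloxy)propyl]-3-methoxyphenoxy}-3-methoxy-5-propylphenol | CCCc1cc(O)c(Oc2cc(CCCOCc3ccccc3)cc(OC)c2OCc2ccccc2)c(OC)c1
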